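**Retrosynthetic overview**
1. Target 12 ⇐ triol diene 11 by site-selective O-acetylation at C7 (last step).
2. (12Z)-Diene of 11 ⇐ lactol 9 by one-pot γ-silylallylboration/Peterson elimination (C12=C13 bond and Z geometry).
3. Ring B oxygens ⇐ C–O bond formation on the intact decalin: Ru-catalysed ketohydroxylation of a Δ7 alkene (C7=O, C8–O, relactonization), enolate hydroxylation (C6–O), hydride reduction (C7–H).
4. Δ7 ester 4 ⇐ ent-sclareolide 2 (E1 opening); 2 ⇐ (3E,7E)-homofarnesic acid 1 by enantioselective proton-initiated bicyclization terminated by C8–O lactonization.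
5. Ring order: rings A and B and the γ-lactone form together in step 1; the lactone is opened and re-formed (steps 2–3) and finally opened to the side chain (step 6).

Assumption: the SMILES is read literally as (5R,6S,7R,8R,9S,10R,12Z), an ent-labdane whose decalin is antipodal to natural (+)-sclareolide, so sclareol/sclareolide cannot serve as chiral pool; (3E,7E)-homofarnesic acid is taken as a purchasable fragrance intermediate.

Reagent note: the step 6 boronate is not commercial; it would be made separately by lithiation of (but-3-en-2-yl)trimethylsilane (s-BuLi/TMEDA) and trapping with i-PrOBpin, and its E:Z purity sets the 12Z:12E ratio.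

Step 1
Reactants: 1 (3E,7E)-homofarnesic acid
Product: 2 ent-sclareolide [(3aS,5aR,9aR,9bS)-lactone]
Conditions: (S)-2′-(2-fluorobenzyloxy)-1,1′-binaphthalen-2-ol·SnCl4 (1.2 equiv), toluene, −78 °C, 48 h; recrystallisation from hexane
Reagents that add atoms: none
Why: Yamamoto-type Lewis-acid-assisted chiral Brønsted acid (LBA) proton-initiated polyene cyclization, in which chair–chair folding with anti addition across both E alkenes gives the trans-decalin with the C10 methyl and the C9 side chain cis, the carboxyl oxygen closes the trans-fused γ-lactone (C8–O equatorial), the (S)-reagent (antipode of the one that leads to the natural series) sets C5, C8, C9 and C10 in the ent series, and crystallisation raises the expected 75–90% ee to at least 98%.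

Step 2
Reactants: 2 ent-sclareolide
Product: 4 methyl ent-13,14,15,16-tetranorlabd-7-en-12-oate, via Δ7 acid 3 (not isolated)
Conditions: conc. H2SO4 (0.5 equiv), MeOH, 23 °C, 48 h; AgNO3-impregnated SiO2 chromatography
Reagents that add atoms: methanol, SMILES CO
Why: Acid-catalysed alkyl–oxygen cleavage of the tertiary lactone (E1 elimination) followed by Fischer esterification, in which the C8 cation loses the axial H7 aligned with the empty orbital to give mainly the trisubstituted Δ7 alkene, the methyl ester blocks relactonization, and no stereocentre is touched.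

Step 3
Reactants: 4 methyl ent-13,14,15,16-tetranorlabd-7-en-12-oate
Product: 6 ent-7-oxo-13,14,15,16-tetranorlabdan-12,8α-olide, via hydroxy keto ester 5 (not isolated)
Conditions: RuCl3·xH2O (1 mol%), Oxone (2KHSO5·KHSO4·K2SO4, 2.5 equiv), NaHCO3 (5 equiv), EtOAc–MeCN–H2O (6:6:1), 23 °C; then TsOH·H2O (10 mol%), toluene, 60 °C
Reagents that add atoms: potassium peroxymonosulfate (active part of Oxone), SMILES [K+].[O-]S(=O)(=O)OO
Why: RuO4-catalysed ketohydroxylation of a trisubstituted alkene (Plietker-type [3+2] addition and oxidation of the ruthenate ester), in which RuO4 adds to the face of C7=C8 opposite the axial C10 methyl so that the new tertiary C8–O bond is equatorial (ent-8α, methyl axial) and the carbonyl sits at the CH terminus C7, after which acid closes the trans-fused γ-lactone with loss of methanol.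

Step 4
Reactants: 6 ent-7-oxo-13,14,15,16-tetranorlabdan-12,8α-olide
Product: 8 ent-6α-hydroxy-7-oxo-13,14,15,16-tetranorlabdan-12,8α-olide, via potassium enolate 7 (not isolated)
Conditions: KN(SiMe3)2 (1.1 equiv), THF, −78 °C; then 2-(phenylsulfonyl)-3-phenyloxaziridine (1.3 equiv), −78 °C; AcOH quench
Reagents that add atoms: 2-(phenylsulfonyl)-3-phenyloxaziridine (Davis oxaziridine), SMILES O=S(=O)(c1ccccc1)N1OC1c1ccccc1
Why: Davis oxaziridine hydroxylation of a ketone enolate, in which C6 is the only enolisable position of the ketone (C8 is quaternary) and the oxidant can reach C6 only from the face opposite the two syn-axial methyls on C4 and C10, giving the equatorial ent-6α alcohol (cis to H5).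

Step 5
Reactants: 8 ent-6α-hydroxy-7-oxo-13,14,15,16-tetranorlabdan-12,8α-olide
Product: 9 ent-8α,12-epoxy-13,14,15,16-tetranorlabdane-6α,7β,12-triol (lactol as C12 epimers)
Conditions: i-Bu2AlH (4.5 equiv), CH2Cl2, −78 °C, 2 h; aqueous work-up
Reagents that add atoms: none
Why: Diisobutylaluminium hydride reduction, in which the C7 ketone takes hydride axially on the face opposite the adjacent axial C8 methyl to give the equatorial ent-7β alcohol trans to both neighbouring oxygens, while the lactone stops at the tetrahedral aluminate and gives the lactol.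

Step 6
Reactants: 9 ent-8α,12-epoxy-13,14,15,16-tetranorlabdane-6α,7β,12-triol
Product: 11 ent-(12Z)-labda-12,14-diene-6α,7β,8α-triol, via borate adduct 10 (not isolated)
Conditions: (E)-pinB–CH2CH=C(Me)SiMe3 (1.5 equiv), toluene, 70 °C, 24 h; then KH (6 equiv), THF, 0 to 23 °C
Reagents that add atoms: (E)-4,4,5,5-tetramethyl-2-[3-(trimethylsilyl)but-2-en-1-yl]-1,3,2-dioxaborolane, SMILES C[Si](C)(C)/C(C)=C/CB1OC(C)(C)C(C)(C)O1
Why: Proposed new method: a one-pot γ-silylallylboration/Peterson elimination with a γ-methyl-γ-silyl allylboronate on a free lactol, in which the open hydroxy aldehyde reacts through a closed chair (Zimmerman–Traxler) transition state that places the E-disposed SiMe3 anti to the new C12 oxygen at a quaternary C13, and potassium-alkoxide-triggered syn elimination of Me3SiO– then forces C11 and the vinyl group cis (the 12Z diene) whichever C12 epimer forms, the closest known chemistry being Hoffmann-type allylboration of aldehydes and the Tsai–Matteson γ-silylallylboronate/Peterson route to unsubstituted terminal Z-dienes, which to my knowledge has not been shown for a γ,γ-disubstituted silyl boronate or on an unprotected lactol polyol.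

Step 7
Reactants: 11 ent-(12Z)-labda-12,14-diene-6α,7β,8α-triol
Product: 12 ent-(12Z)-7β-acetoxylabda-12,14-diene-6α,8α-diol (target)
Conditions: Ac2O (1.1 equiv), pyridine, 0 °C
Reagents that add atoms: acetic anhydride, SMILES CC(=O)OC(C)=O
Why: Kinetically controlled O-acylation (acetylation), in which the tertiary C8 hydroxyl is inert and the equatorial C6 hydroxyl is shielded by a syn-pentane (peri) contact with the equatorial C4 methyl, so the C7 hydroxyl with only gauche neighbours reacts first and no stereocentre is changed.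

**Compound list**
1 | (3E,7E)-4,8,12-trimethyltrideca-3,7,11-trienoic acid (homofarnesic acid) | CC(C)=CCC/C(C)=C/CC/C(C)=C/CC(=O)O | starting material
2 | ent-sclareolide, (3aS,5aR,9aR,9bS)-3a,6,6,9a-tetramethyldecahydronaphtho[2,1-b]furan-2(1H)-one | O=C1C[C@@H]2[C@@](C)(O1)CC[C@@H]3C(C)(C)CCC[C@]32C | intermediate
3 | ent-13,14,15,16-tetranorlabd-7-en-12-oic acid | OC(=O)C[C@@H]1C(C)=CC[C@@H]2C(C)(C)CCC[C@]21C | intermediate (not isolated)
4 | methyl ent-13,14,15,16-tetranorlabd-7-en-12-oate | COC(=O)C[C@@H]1C(C)=CC[C@@H]2C(C)(C)CCC[C@]21C | intermediate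
5 | methyl ent-8α-hydroxy-7-oxo-13,14,15,16-tetranorlabdan-12-oate | COC(=O)C[C@@H]1[C@@](C)(O)C(=O)C[C@@H]2C(C)(C)CCC[C@]21C | intermediate (not isolated)
6 | ent-7-oxo-13,14,15,16-tetranorlabdan-12,8α-olide (7-oxo-ent-sclareolide) | O=C1C[C@@H]2[C@@](C)(O1)C(=O)C[C@@H]3C(C)(C)CCC[C@]32C | intermediate
7 | potassium C6(7)-enolate of 6 | O=C1C[C@@H]2[C@@](C)(O1)C([O-])=C[C@@H]3C(C)(C)CCC[C@]32C.[K+] | intermediate (not isolated)
8 | ent-6α-hydroxy-7-oxo-13,14,15,16-tetranorlabdan-12,8α-olide (6-OH equatorial, cis to H5) | O=C1C[C@@H]2[C@@](C)(O1)C(=O)[C@@H](O)[C@@H]3C(C)(C)CCC[C@]32C | intermediate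
9 | ent-8α,12-epoxy-13,14,15,16-tetranorlabdane-6α,7β,12-triol (lactol, both C12 epimers) | OC1C[C@@H]2[C@@](C)(O1)[C@H](O)[C@@H](O)[C@@H]3C(C)(C)CCC[C@]32C | intermediate
10 | 12-O-pinacolborate of ent-13-(trimethylsilyl)labd-14-ene-6α,7β,8α,12-tetraol, (12R,13S) isomer shown, formed together with the (12S,13R) isomer (Si anti to O12 in both) | C=C[C@](C)([Si](C)(C)C)[C@H](OB1OC(C)(C)C(C)(C)O1)C[C@@H]1[C@@](C)(O)[C@H](O)[C@@H](O)[C@@H]2C(C)(C)CCC[C@]21C | intermediate (not isolated)
11 | ent-(12Z)-labda-12,14-diene-6α,7β,8α-triol | C=C/C(C)=C\C[C@@H]1[C@@](C)(O)[C@H](O)[C@@H](O)[C@@H]2C(C)(C)CCC[C@]21C | intermediate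
12 | ent-(12Z)-7β-acetoxylabda-12,14-diene-6α,8α-diol, (5R,6S,7R,8R,9S,10R), CNP0225877.2 | C=C/C(C)=C\C[C@@H]1[C@@](C)(O)[C@H](OC(C)=O)[C@@H](O)[C@@H]2C(C)(C)CCC[C@]21C | target

**Totals and risks**
Total step count: 7. Longest linear sequence: 7 (fully linear from 1).

The three steps most likely to fail:

Step 2 (regiochemistry of the E1 opening; the Δ8(17) and Δ8(9) isomers may compete with Δ7). The fallback sets out from 2 and comes back at 4. Saponify 2 (KOH, aqueous MeOH) and methylate the carboxylate (MeI, K2CO3, DMF) to the hydroxy ester methyl ent-8α-hydroxy-13,14,15,16-tetranorlabdan-12-oate F1. Dehydrate under kinetic conditions (SOCl2, pyridine, CH2Cl2, −78 °C), where the equatorial chlorosulfite has only the methyl hydrogens antiperiplanar, to the exocyclic alkene methyl ent-13,14,15,16-tetranorlabd-8(17)-en-12-oate F2. Then move the double bond into the ring with RhCl3·3H2O (cat.) in EtOH at 70 °C, stopping before the tetrasubstituted isomer builds up, to give 4.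

Step 6 (the proposed new step; the lactol may react sluggishly with the hindered boronate, or the E:Z purity of the reagent may erode the diene geometry). The fallback uses known chemistry, sets out from 9 and comes back at 11. Stork–Zhao olefination of 9 with the ylide from (1-iodoethyl)triphenylphosphonium iodide and NaN(SiMe3)2 (5 equiv, THF, −78 to −20 °C) gives the vinyl iodide ent-(12Z)-13-iodo-14,15-dinorlabd-12-ene-6α,7β,8α-triol F3 (iodine cis to C11). Suzuki–Miyaura coupling with vinylboronic acid pinacol ester (Pd(PPh3)4, aqueous K3PO4, THF, 50 °C) then replaces iodine by vinyl with retention to give 11.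

Step 7 (site selectivity between the C6 and C7 hydroxyls). The fallback sets out from 8 and comes back at 12; it blocks O6 before C7 carries a hydroxyl. Silylate 8 (TBSOTf, 2,6-lutidine, CH2Cl2, 0 °C) to ent-6α-(tert-butyldimethylsilyloxy)-7-oxo-13,14,15,16-tetranorlabdan-12,8α-olide F4. Reduce as in step 5 (i-Bu2AlH, −78 °C) to the lactol ent-6α-(tert-butyldimethylsilyloxy)-8α,12-epoxy-13,14,15,16-tetranorlabdane-7β,12-diol F5. Build the diene by the low-temperature Stork–Zhao/Suzuki sequence described above (which avoids silyl migration), through ent-(12Z)-6α-(tert-butyldimethylsilyloxy)-13-iodo-14,15-dinorlabd-12-ene-7β,8α-diol F6 to ent-(12Z)-6α-(tert-butyldimethylsilyloxy)labda-12,14-diene-7β,8α-diol F7. Acetylate the only free secondary hydroxyl (Ac2O, DMAP, Et3N) to ent-(12Z)-7β-acetoxy-6α-(tert-butyldimethylsilyloxy)labda-12,14-dien-8α-ol F8, and remove the silyl ether with HF·pyridine (THF, 0 °C) to give 12.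

Further compounds
F1 | step 2 | methyl ent-8α-hydroxy-13,14,15,16-tetranorlabdan-12-oate | COC(=O)C[C@@H]1[C@@](C)(O)CC[C@@H]2C(C)(C)CCC[C@]21C
F2 | step 2 | methyl ent-13,14,15,16-tetranorlabd-8(17)-en-12-oate | COC(=O)C[C@@H]1C(=C)CC[C@@H]2C(C)(C)CCC[C@]21C
F3 | step 6 | ent-(12Z)-13-iodo-14,15-dinorlabd-12-ene-6α,7β,8α-triol | C/C(I)=C/C[C@@H]1[C@@](C)(O)[C@H](O)[C@@H](O)[C@@H]2C(C)(C)CCC[C@]21C
F4 | step 7 | ent-6α-(tert-butyldimethylsilyloxy)-7-oxo-13,14,15,16-tetranorlabdan-12,8α-olide | O=C1C[C@@H]2[C@@](C)(O1)C(=O)[C@@H](O[Si](C)(C)C(C)(C)C)[C@@H]3C(C)(C)CCC[C@]32C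
F5 | step 7 | ent-6α-(tert-butyldimethylsilyloxy)-8α,12-epoxy-13,14,15,16-tetranorlabdane-7β,12-diol | OC1C[C@@H]2[C@@](C)(O1)[C@H](O)[C@@H](O[Si](C)(C)C(C)(C)C)[C@@H]3C(C)(C)CCC[C@]32C
F6 | step 7 | ent-(12Z)-6α-(tert-butyldimethylsilyloxy)-13-iodo-14,15-dinorlabd-12-ene-7β,8α-diol | C/C(I)=C/C[C@@H]1[C@@](C)(O)[C@H](O)[C@@H](O[Si](C)(C)C(C)(C)C)[C@@H]2C(C)(C)CCC[C@]21C
F7 | step 7 | ent-(12Z)-6α-(tert-butyldimethylsilyloxy)labda-12,14-diene-7β,8α-diol | C=C/C(C)=C\C[C@@H]1[C@@](C)(O)[C@H](O)[C@@H](O[Si](C)(C)C(C)(C)C)[C@@H]2C(C)(C)CCC[C@]21C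
F8 | step 7 | ent-(12Z)-7β-acetoxy-6α-(tert-butyldimethylsilyloxy)labda-12,14-dien-8α-ol | C=C/C(C)=C\C[C@@H]1[C@@](C)(O)[C@H](OC(C)=O)[C@@H](O[Si](C)(C)C(C)(C)C)[C@@H]2C(C)(C)CCC[C@]21C
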